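**Retrosynthetic overview**
1. The labile (3R) centre is made last, by enantioselective hydrogenation of C2=C3 of the matching isoflavone under direction of the free 2'-OH.
2. The C5'–geranyl bond is cut next: Friedel–Crafts geranylation of 7,2',4'-trihydroxyisoflavone with geraniol.
3. The three phenols go back to methyl ethers, which are cleaved at the robust, achiral isoflavone stage.
4. Ring C is the only ring built. It comes from a 2'-hydroxychalcone in one flask: O1–C2 closure at Cβ, then a 2→3 aryl shift, then loss of water.
5. The chalcone comes from paeonol and 2,4-dimethoxybenzaldehyde. Rings A and B are bought.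

Assumption: no close precedent fixes the sense of induction in step 5, so the DuanPhos antipode is defined as the one that delivers hydrogen to the Si face of C3; both hands of the ligand are equally available, and the first run shows which gives the (R)-ketone.

**Route**

Step 1
Reactants: 1 paeonol (2'-hydroxy-4'-methoxyacetophenone); 2 the aldehyde 2,4-dimethoxybenzaldehyde
Product: 3 (E)-2'-hydroxy-2,4,4'-trimethoxychalcone
Conditions: KOH (50 % aq), EtOH, rt, 36 h; then cold aq HCl to pH 3; recrystallise from EtOH
Reagents that add atoms: none
Why: This is a Claisen–Schmidt aldol condensation, in which the acetophenone enolate adds to the non-enolisable aldehyde and E1cB loss of water gives only the conjugated E-enone, with no stereocentre formed.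

Step 2
Reactants: 3 (E)-2'-hydroxy-2,4,4'-trimethoxychalcone
Product: 6 2'-hydroxydaidzein trimethyl ether (7,2',4'-trimethoxyisoflavone), via trans-3-iodanylflavanone 4 (not isolated), via 2-hydroxyisoflavanone 5 (not isolated)
Conditions: PhI(OH)OTs (1.1 equiv, in portions), MeCN (2 % H2O), 0 °C → 40 °C, 3 h
Reagents that add atoms: none
Why: Proposed new method: the trivalent iodine of PhI(OH)OTs attacks Cα of the donor-substituted styrenyl C=C and the chelated 2'-OH closes ring C at the benzylic Cβ in the 6-endo sense used by chalcone isomerase (any flavanone formed by TsOH-catalysed oxa-Michael closure reaches the same species through its enol) to give trans-iodane 4, whose diaxial conformer places the 2,4-dimethoxyphenyl group antiperiplanar to the PhI nucleofuge so that it shifts from C2 to C3 through a phenonium ion as in the isoflavone synthase step, after which water traps the C2 oxocarbenium ion as lactol 5 and TsOH dehydrates it to the aromatic pyrone, leaving no stereocentre; the closest known reaction types are the Koser-reagent 2,3-aryl migration of flavanones and the hypervalent-iodine oxidative rearrangement of chalcones in methanol.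

Step 3
Reactants: 6 2'-hydroxydaidzein trimethyl ether
Product: 7 2'-hydroxydaidzein (7,2',4'-trihydroxyisoflavone)
Conditions: BBr3 (6 equiv), CH2Cl2, −78 °C → rt, 14 h; ice-water
Reagents that add atoms: none
Why: BBr3 demethylation (boron complexation, then SN2 attack of bromide on methyl) frees all three phenols at the only stage where the molecule is flat, achiral and acid-stable, before the acid-sensitive geranyl chain and the labile C3 centre exist.

Step 4
Reactants: 7 2'-hydroxydaidzein; 8 geraniol
Product: 9 5'-geranyl-7,2',4'-trihydroxyisoflavone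
Conditions: BF3·OEt2 (30 mol %), 1,4-dioxane, 10 °C → rt, 3 h, 8 (1.2 equiv) added over 1 h; stopped at about 70 % conversion, chromatography
Reagents that add atoms: none
Why: In this Friedel–Crafts allylation (the reaction type that turns olivetol into cannabigerol) the geranyl cation attacks the only electron-rich ring, the ring B resorcinol (ring A is deactivated by the pyrone carbonyl), at C5', which is para to 2'-OH, ortho to 4'-OH and less hindered than C3' between two hydroxyls; the E-alkene survives at this temperature and no stereocentre is formed.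

Step 5
Reactants: 9 5'-geranyl-7,2',4'-trihydroxyisoflavone
Product: 10 (3R)-5'-geranyl-7,2',4'-trihydroxyisoflavanone (CNP0142504.1)
Conditions: [Rh(cod)2]BF4 (2 mol %), DuanPhos (2.2 mol %, the enantiomer that delivers the (R)-ketone), H2 (20 bar), degassed THF, rt, 16 h, no base; short acid-washed silica plug
Reagents that add atoms: none
Why: Proposed new method: the free 2'-OH binds the cationic monovalent rhodium centre and holds C2=C3 in a five-membered chelate, so H2 adds syn to the Si face of C3 selected by the P-stereogenic bisphosphine and the C3–H bond arises by reductive elimination from a carbon-bound alkyl rather than by protonation of a free enol, which sets (3R) under kinetic control in a base-free medium where the α-aryl ketone does not racemise, while the unactivated trisubstituted geranyl alkenes and the aryl ketone are not touched by this catalyst class; the closest known reaction type is the hydroxyl-directed rhodium-catalysed asymmetric hydrogenation of ortho-hydroxystyrenes, and isoflavone reductase shows the same dependence on the 2'-OH.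

**Compound list**
1 | paeonol (2'-hydroxy-4'-methoxyacetophenone) | CC(=O)c1ccc(OC)cc1O | starting material
2 | 2,4-dimethoxybenzaldehyde | COc1ccc(C=O)c(OC)c1 | starting material
3 | (E)-1-(2-hydroxy-4-methoxyphenyl)-3-(2,4-dimethoxyphenyl)prop-2-en-1-one | COc1ccc(C(=O)/C=C/c2ccc(OC)cc2OC)c(O)c1 | intermediate
4 | trans-2-(2,4-dimethoxyphenyl)-7-methoxy-3-[phenyl(tosyloxy)-λ3-iodanyl]chroman-4-one, racemic, (2S,3S) enantiomer drawn | COc1ccc2C(=O)[C@@H]([I](c3ccccc3)OS(=O)(=O)c3ccc(C)cc3)[C@H](c3ccc(OC)cc3OC)Oc2c1 | intermediate
5 | 3-(2,4-dimethoxyphenyl)-2-hydroxy-7-methoxychroman-4-one, racemic mixture of C2 epimers | COc1ccc2C(=O)C(c3ccc(OC)cc3OC)C(O)Oc2c1 | intermediate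
6 | 7,2',4'-trimethoxyisoflavone | COc1ccc(C2=COc3cc(OC)ccc3C2=O)c(OC)c1 | intermediate
7 | 7,2',4'-trihydroxyisoflavone (2'-hydroxydaidzein) | Oc1ccc(C2=COc3cc(O)ccc3C2=O)c(O)c1 | intermediate
8 | geraniol, (E)-3,7-dimethylocta-2,6-dien-1-ol | CC(C)=CCC/C(C)=C/CO | starting material
9 | 5'-[(E)-3,7-dimethylocta-2,6-dienyl]-7,2',4'-trihydroxyisoflavone | CC(C)=CCC/C(C)=C/Cc1cc(C2=COc3cc(O)ccc3C2=O)c(O)cc1O | intermediate
10 | (3R)-5'-[(E)-3,7-dimethylocta-2,6-dienyl]-7,2',4'-trihydroxyisoflavanone | CC(C)=CCC/C(C)=C/Cc1cc([C@@H]2COc3cc(O)ccc3C2=O)c(O)cc1O | target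

**Step count and weak points**
Total steps: 5. Longest linear sequence: 5 (1 → 3 → 6 → 7 → 9 → 10).

Step 5 is the most uncertain step.
- A chromone C=C has not been hydrogenated this way, so rate and ee are unknown.
- The 4'-OH could steer the catalyst to the proximal geranyl alkene.
- The product racemises on contact with base.

The fallback sets out from 9 and comes back at 10. It replaces direct hydrogenation by over-reduction with dynamic kinetic resolution, followed by re-oxidation. TBSCl and imidazole in DMF give 5'-geranyl-7,2',4'-tris(tert-butyldimethylsilyloxy)isoflavone F3. RuCl[(R,R)-TsDPEN](p-cymene) with HCO2H/Et3N in EtOAc at 40 °C then reduces C2=C3, lets C3 epimerise, and reduces only the (3R)-ketone. This gives the cis alcohol (3R,4R)-5'-geranyl-7,2',4'-tris(tert-butyldimethylsilyloxy)isoflavan-4-ol F4. Dess–Martin periodinane in CH2Cl2 at 0 °C returns the ketone without touching C3, giving (3R)-5'-geranyl-7,2',4'-tris(tert-butyldimethylsilyloxy)isoflavanone F5. HF·pyridine in THF at 0 °C then frees the phenols to give 10.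

Step 2 is the second risk. PhI(OH)OTs may attack C5 of the very electron-rich dimethoxyphenyl ring to give a diaryliodonium salt, or it may oxidise the free phenol, before it engages the alkene. The fallback sets out from 3 and comes back at 6. It moves the aryl shift into the open chain with a different oxidant and closes ring C afterwards. Tl(NO3)3·3H2O (trivalent thallium) in MeOH/HC(OMe)3 at rt gives 2-(2,4-dimethoxyphenyl)-1-(2-hydroxy-4-methoxyphenyl)-3,3-dimethoxypropan-1-one F1. Aqueous HCl in refluxing MeOH then cyclises F1 through the unmasked aldehyde carbon to 6.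

Step 4 is the third risk.
- The 3'-isomer and bis-geranylated material will form alongside 9.
- BF3 can close the new ortho-geranylphenol to a chroman.
- A yield above 40 % is not to be expected.

The fallback sets out from 7 and comes back at 9. It replaces the cationic C–C bond formation by halogenation and cross-electrophile coupling. NBS (1.0 equiv) in MeCN at −20 °C brominates para to the 2'-OH to give 5'-bromo-7,2',4'-trihydroxyisoflavone F2, which is easily purified. NiCl2(dme) with 4,4'-di-tert-butyl-2,2'-bipyridine, Zn and geranyl acetate in DMA at 40 °C then joins the aryl bromide to the unsubstituted terminus of the geranyl π-allyl nickel species, giving 9.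

**Further compounds**
F1 | step 2 | 2-(2,4-dimethoxyphenyl)-1-(2-hydroxy-4-methoxyphenyl)-3,3-dimethoxypropan-1-one (racemic) | COc1ccc(C(=O)C(C(OC)OC)c2ccc(OC)cc2OC)c(O)c1
F2 | step 4 | 5'-bromo-7,2',4'-trihydroxyisoflavone | Oc1cc(O)c(C2=COc3cc(O)ccc3C2=O)cc1Br
F3 | step 5 | 5'-geranyl-7,2',4'-tris(tert-butyldimethylsilyloxy)isoflavone | CC(C)=CCC/C(C)=C/Cc1cc(C2=COc3cc(O[Si](C)(C)C(C)(C)C)ccc3C2=O)c(O[Si](C)(C)C(C)(C)C)cc1O[Si](C)(C)C(C)(C)C
F4 | step 5 | (3R,4R)-5'-geranyl-7,2',4'-tris(tert-butyldimethylsilyloxy)isoflavan-4-ol | CC(C)=CCC/C(C)=C/Cc1cc([C@@H]2COc3cc(O[Si](C)(C)C(C)(C)C)ccc3[C@@H]2O)c(O[Si](C)(C)C(C)(C)C)cc1O[Si](C)(C)C(C)(C)C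
F5 | step 5 | (3R)-5'-geranyl-7,2',4'-tris(tert-butyldimethylsilyloxy)isoflavanone | CC(C)=CCC/C(C)=C/Cc1cc([C@@H]2COc3cc(O[Si](C)(C)C(C)(C)C)ccc3C2=O)c(O[Si](C)(C)C(C)(C)C)cc1O[Si](C)(C)C(C)(C)C
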